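Prostanoid numbering is used (C1 acid carbon, ring C8–C12, C9 carbonyl, C15 acetoxy carbon). The ring is a 4,5-disubstituted cyclopent-2-enone in which C9 lies between C8 and C10, so C8–C9(O)–C10–C11–C12 is a latent 2-oxy-pentadienyl cation; its 4π closure joins C8 to C12 and leaves C10=C11, as in the oxidopentadienyl cyclisation presumed for the allene oxide route to cyclopentenone oxylipins.
Retrosynthesis: the tert-butyl ester is cleaved; C8–C12 is cut and C10=C11 returned to C11=C12, giving the acyclic enyne pivalate 10 (C8≡C9, C10–OPiv, 11E,13E-diene); C9–C10 is cut to alkyne 8 and dienal 6; C13=C14 is cut to phosphonate 1 and enal 2.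
Forward: the chain is joined at C13=C14 (olefination), then at C9–C10 (alkynylation); the only ring is closed in one gold-catalysed cycloisomerisation and the acid is unmasked last.
Stereochemistry: C15 by reagent-controlled ketone reduction; C10 (sacrificial) by catalytic asymmetric alkynylation; C12 from C10 by chirality transfer in the ring closure; C8 by equilibration to the trans ketone.

Key step: step 8

Assumption: (R,R)-ProPhenol is taken to deliver the alkynyl group to the Re face of the enal carbonyl (10S carbinol); the configuration of 9 is checked by Mosher ester analysis, and the (S,S)-ligand is used instead, with nothing else changed, if the sense of the addition or of the later chirality transfer is the opposite.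

Step 1
Reactants: 1 dimethyl (2-oxoheptyl)phosphonate; 2 (E)-4,4-dimethoxybut-2-enal
Product: 3 (7E,9E)-11,11-dimethoxyundeca-7,9-dien-6-one
Conditions: LiCl, i-Pr2NEt, MeCN, 0 °C to rt
Reagents that add atoms: none
Why: Horner–Wadsworth–Emmons olefination under Masamune–Roush conditions, in which the stabilised β-ketophosphonate anion should form the new C13=C14 bond E-selectively while the mild base leaves the enal geometry and the acetal untouched.

Step 2
Reactants: 3 (7E,9E)-11,11-dimethoxyundeca-7,9-dien-6-one
Product: 4 (6S,7E,9E)-11,11-dimethoxyundeca-7,9-dien-6-ol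
Conditions: (R)-2-methyl-CBS-oxazaborolidine (0.2 equiv), catecholborane, toluene, −78 °C; MeOH quench, aq. NaOH wash
Reagents that add atoms: none
Why: Corey–Bakshi–Shibata reduction, in which the dienyl group acts as the large and the n-pentyl group as the small substituent, so the (R)-catalyst should deliver hydride 1,2 to the face that gives the S allylic alcohol (the future C15).

Step 3
Reactants: 4 (6S,7E,9E)-11,11-dimethoxyundeca-7,9-dien-6-ol
Product: 5 (6S,7E,9E)-11,11-dimethoxyundeca-7,9-dien-6-yl acetate
Conditions: Ac2O, pyridine, DMAP (cat.), CH2Cl2, 0 °C to rt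
Reagents that add atoms: acetic anhydride CC(=O)OC(C)=O
Why: DMAP-catalysed O-acylation of a secondary allylic alcohol under basic conditions that touch neither the acetal nor the stereocentre.

Step 4
Reactants: 5 (6S,7E,9E)-11,11-dimethoxyundeca-7,9-dien-6-yl acetate
Product: 6 (2E,4E,6S)-6-acetoxyundeca-2,4-dienal
Conditions: pyridinium p-toluenesulfonate (cat.), THF/H2O 4:1, rt
Reagents that add atoms: water O
Why: acid-catalysed acetal hydrolysis through a diene-stabilised oxocarbenium ion, fast enough under buffered conditions to spare the allylic acetate and the E,E geometry.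

Step 5
Reactants: 7 non-8-ynoic acid
Product: 8 tert-butyl non-8-ynoate
Conditions: tert-butyl 2,2,2-trichloroacetimidate, BF3·OEt2 (cat.), CH2Cl2/cyclohexane, rt
Reagents that add atoms: tert-butyl 2,2,2-trichloroacetimidate CC(C)(C)OC(=N)C(Cl)(Cl)Cl
Why: acid-catalysed tert-butylation of a carboxylic acid by a trichloroacetimidate (tert-butyl cation transfer), compatible with the terminal alkyne.

Step 6
Reactants: 6 (2E,4E,6S)-6-acetoxyundeca-2,4-dienal; 8 tert-butyl non-8-ynoate (3 equiv, excess recovered)
Product: 9 tert-butyl (10S,11E,13E,15S)-15-acetoxy-10-hydroxyicosa-11,13-dien-8-ynoate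
Conditions: (R,R)-ProPhenol [2,6-bis{[(R)-2-(hydroxydiphenylmethyl)pyrrolidin-1-yl]methyl}-4-methylphenol] (20 mol %), Me2Zn (3 equiv), Ph3PO (40 mol %), toluene, 0 °C; aq. NH4Cl
Reagents that add atoms: none
Why: catalytic enantioselective alkynylation of an aldehyde with the dinuclear ProPhenol–Me2Zn catalyst, in which the methylzinc alkynyl species generated in situ from 8 adds 1,2 to the enal inside the chiral pocket to set C10, while Me2Zn leaves the acetate and the tert-butyl ester alone.

Step 7
Reactants: 9 tert-butyl (10S,11E,13E,15S)-15-acetoxy-10-hydroxyicosa-11,13-dien-8-ynoate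
Product: 10 tert-butyl (10S,11E,13E,15S)-15-acetoxy-10-(pivaloyloxy)icosa-11,13-dien-8-ynoate
Conditions: PivCl, Et3N, DMAP (cat.), CH2Cl2, 0 °C
Reagents that add atoms: pivaloyl chloride CC(C)(C)C(Cl)=O
Why: DMAP-catalysed acylation with retention at C10, which installs the migrating group for the ring closure and differentiates it from the C15 acetate.

Step 8
Reactants: 10 tert-butyl (10S,11E,13E,15S)-15-acetoxy-10-(pivaloyloxy)icosa-11,13-dien-8-ynoate
Product: 13 tert-butyl 7-[(1R,2S)-2-[(1E,3S)-3-acetoxyoct-1-en-1-yl]-5-oxocyclopent-3-en-1-yl]heptanoate, via cyclopentadienyl pivalate 11 (not isolated), via cis ketone 12 (not isolated)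
Conditions: Ph3PAuCl (5 mol %), AgSbF6 (5 mol %), MeCN, H2O (3 equiv), −20 °C to rt; then Et3N (1 equiv), rt
Reagents that add atoms: none
Why: The cationic monovalent gold complex Ph3PAu+ activates the C8≡C9 alkyne, the pivalate carbonyl oxygen adds to C9 and the C10–O bond then breaks, so that a 1,2-acyloxy shift gives a C8-aurated 2-pivaloyloxy-pentadienyl cation spanning C8–C12, which closes between C8 and C12 and, after loss of Ph3PAu+, leaves the new C10=C11 bond in dienyl ester 11; water then cleaves the acyl–oxygen bond of 11 (the C9 ketone oxygen is the former pivalate carbonyl oxygen) and the enol is protonated at C8. The closest known reaction type is the gold-catalysed Rautenstrauch rearrangement of 1-alkynyl-2-alkenyl carboxylates to cyclopent-2-enones. The cyclopentene ring is closed by a cationic 4π conrotatory (Nazarov-type) electrocyclisation, in Baldwin terms a 5-endo-trig attack of the aurated carbon C8 on C12. C12 is set by centre-to-helix-to-centre chirality transfer: the C10–O bond ionises perpendicular to the C11=C12 plane and C8 bonds to the opposite face, so the 10S ester with the 11E alkene should give 12S, while C8 is set under thermodynamic control when Et3N equilibrates the kinetically expected cis ketone 12 to the trans ketone 13 through the C8 enolate. The step needs clean 1,2-acyloxy migration, five- rather than seven-membered closure of the diene-extended cation and retention of its helicity; the 11E geometry (a C8–C14 bond would place a trans double bond in a seven-membered ring) and the electron-withdrawing C15 acetate, which keeps the positive charge at C12 rather than C14, should secure the ring size, and a competing 1,3-shift to the allenyl pivalate is reversible under the cationic gold catalyst and should drain back through the 1,2-pathway.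

Step 9
Reactants: 13 tert-butyl 7-[(1R,2S)-2-[(1E,3S)-3-acetoxyoct-1-en-1-yl]-5-oxocyclopent-3-en-1-yl]heptanoate
Product: 14 7-[(1R,2S)-2-[(1E,3S)-3-acetoxyoct-1-en-1-yl]-5-oxocyclopent-3-en-1-yl]heptanoic acid
Conditions: CF3CO2H/CH2Cl2 1:4, 0 °C; toluene azeotrope
Reagents that add atoms: none
Why: acidolysis of the tert-butyl ester by alkyl–oxygen cleavage (unimolecular loss of the tert-butyl cation as isobutene), which should leave the secondary acetate, the enone and both ring stereocentres untouched at 0 °C.

Compound list
1 | dimethyl (2-oxoheptyl)phosphonate | CCCCCC(=O)CP(=O)(OC)OC | starting material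
2 | (E)-4,4-dimethoxybut-2-enal | COC(OC)/C=C/C=O | starting material
3 | (7E,9E)-11,11-dimethoxyundeca-7,9-dien-6-one | CCCCCC(=O)/C=C/C=C/C(OC)OC | intermediate
4 | (6S,7E,9E)-11,11-dimethoxyundeca-7,9-dien-6-ol | CCCCC[C@@H](/C=C/C=C/C(OC)OC)O | intermediate
5 | (6S,7E,9E)-11,11-dimethoxyundeca-7,9-dien-6-yl acetate | CCCCC[C@@H](/C=C/C=C/C(OC)OC)OC(C)=O | intermediate
6 | (2E,4E,6S)-6-acetoxyundeca-2,4-dienal | CCCCC[C@@H](/C=C/C=C/C=O)OC(C)=O | intermediate
7 | non-8-ynoic acid | C#CCCCCCCC(=O)O | starting material
8 | tert-butyl non-8-ynoate | C#CCCCCCCC(=O)OC(C)(C)C | intermediate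
9 | tert-butyl (10S,11E,13E,15S)-15-acetoxy-10-hydroxyicosa-11,13-dien-8-ynoate | CCCCC[C@@H](/C=C/C=C/[C@H](O)C#CCCCCCCC(=O)OC(C)(C)C)OC(C)=O | intermediate
10 | tert-butyl (10S,11E,13E,15S)-15-acetoxy-10-(pivaloyloxy)icosa-11,13-dien-8-ynoate | CCCCC[C@@H](/C=C/C=C/[C@H](OC(=O)C(C)(C)C)C#CCCCCCCC(=O)OC(C)(C)C)OC(C)=O | intermediate
11 | tert-butyl 7-[(5S)-5-[(1E,3S)-3-acetoxyoct-1-en-1-yl]-2-(pivaloyloxy)cyclopenta-1,3-dien-1-yl]heptanoate | CCCCC[C@@H](/C=C/[C@H]1C=CC(OC(=O)C(C)(C)C)=C1CCCCCCC(=O)OC(C)(C)C)OC(C)=O | intermediate
12 | tert-butyl 7-[(1S,2S)-2-[(1E,3S)-3-acetoxyoct-1-en-1-yl]-5-oxocyclopent-3-en-1-yl]heptanoate (cis, C8 epimer of 13) | CCCCC[C@@H](/C=C/[C@H]1C=CC(=O)[C@H]1CCCCCCC(=O)OC(C)(C)C)OC(C)=O | intermediate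
13 | tert-butyl 7-[(1R,2S)-2-[(1E,3S)-3-acetoxyoct-1-en-1-yl]-5-oxocyclopent-3-en-1-yl]heptanoate | CCCCC[C@@H](/C=C/[C@H]1C=CC(=O)[C@@H]1CCCCCCC(=O)OC(C)(C)C)OC(C)=O | intermediate
14 | 7-[(1R,2S)-2-[(1E,3S)-3-acetoxyoct-1-en-1-yl]-5-oxocyclopent-3-en-1-yl]heptanoic acid | CCCCC[C@@H](/C=C/[C@H]1C=CC(=O)[C@@H]1CCCCCCC(=O)O)OC(C)=O | target

Total steps: 9. Longest linear sequence: 8 (steps 1–4, then 6–9).

Steps most likely to fail

Step 8. The internal alkyne may favour 1,3- over 1,2-acyloxy migration. The diene-extended cation may live long enough to lose its helicity, which would erode the transfer of chirality from C10 to C12, or it may be captured by the C15 acetate. The amine equilibration at C8 may also be accompanied by migration of the ring double bond toward C12. Because C15 is already fixed, a ring formed with the wrong sense at C12 is a diastereomer of 13 and is removed by chromatography.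

Step 6. The addition of an unactivated alkyl alkyne to a dienal may proceed with low enantioselectivity or with the opposite facial sense, and turnover may be slow. The fallback replaces the asymmetric C–C bond formation by addition, oxidation and reagent-controlled reduction, and sets out from 8 and 6. n-BuLi (0.95 equiv relative to 8, THF, −78 °C) converts 8 to its lithium alkynyl derivative, which adds to 6 at −78 °C to give the carbinol as a mixture of C10 epimers, tert-butyl (11E,13E,15S)-15-acetoxy-10-hydroxyicosa-11,13-dien-8-ynoate F1. MnO2 (CH2Cl2, rt) oxidises F1 to the ynone tert-butyl (11E,13E,15S)-15-acetoxy-10-oxoicosa-11,13-dien-8-ynoate F2. Reduction of F2 with (S)-Alpine-Borane (B-isopinocampheyl-9-borabicyclo[3.3.1]nonane from (−)-α-pinene; THF, rt), in which the slim alkynyl group acts as the small substituent, should give the 10S carbinol and so comes back to the route at 9.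

Step 9. Acid may ionise the allylic C15 acetate (loss, allylic transposition or epimerisation) or move the ring double bond during tert-butyl cleavage. The fallback replaces acidolysis by enzymatic hydrolysis and re-acetylation, and sets out from 13. Candida antarctica lipase A or the Bacillus subtilis p-nitrobenzyl esterase, both of which accept tert-butyl esters, with porcine liver esterase added to complete removal of the acetate (phosphate buffer pH 7/acetone, 30 °C), should take off both esters to give the free hydroxy acid 7-[(1R,2S)-2-[(1E,3S)-3-hydroxyoct-1-en-1-yl]-5-oxocyclopent-3-en-1-yl]heptanoic acid F3. Acetylation of F3 (Ac2O, pyridine, 0 °C; aqueous work-up to hydrolyse the mixed anhydride at C1) then comes back to the route at 14.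

Further compounds
F1 | step 6 | tert-butyl (11E,13E,15S)-15-acetoxy-10-hydroxyicosa-11,13-dien-8-ynoate (C10 epimer mixture) | CCCCC[C@@H](/C=C/C=C/C(O)C#CCCCCCCC(=O)OC(C)(C)C)OC(C)=O
F2 | step 6 | tert-butyl (11E,13E,15S)-15-acetoxy-10-oxoicosa-11,13-dien-8-ynoate | CCCCC[C@@H](/C=C/C=C/C(=O)C#CCCCCCCC(=O)OC(C)(C)C)OC(C)=O
F3 | step 9 | 7-[(1R,2S)-2-[(1E,3S)-3-hydroxyoct-1-en-1-yl]-5-oxocyclopent-3-en-1-yl]heptanoic acid | CCCCC[C@@H](/C=C/[C@H]1C=CC(=O)[C@@H]1CCCCCCC(=O)O)O
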